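**Retrosynthetic overview**
1. Aryl ether C–O bond (Mitsunobu): 7-hydroxy-8-methoxycoumarin plus a (2S,3R,5S)-2,3-epoxy-1,5-diol side chain.
2. The epoxy diol comes from reductive opening of a cis-fused epoxy δ-lactone (3,7-dioxabicyclo[4.1.0]heptan-2-one); the lactone ties C1' to O5' and so enforces the C1'/C4'-cis (neryl-type) oxirane.
3. Key step: the epoxy lactone comes from a β-(chloroacetoxy) methyl ketone by intramolecular Darzens condensation. The C2'–C3' bond, the δ-lactone ring and the oxirane ring form in one operation, and both epoxide stereocentres are relayed from C5'.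
4. The keto ester comes from prenal by Brown allylboration (sets C5'), Tsuji–Wacker oxidation and chloroacetylation.
5. Ring order: benzene ring bought; coumarin pyranone ring by Pechmann-type propiolate annulation (side branch); δ-lactone and oxirane together (key step); the lactone ring is then opened and the oxirane kept.

Assumption: side-chain carbons are numbered C1' (ArO–CH2) to C8'. Read this way the target is (2'S,3'R,5'S) with C1' and C4' cis on the oxirane. Compound 2 is used as its preformed, salt-free solution.

**Step 1**
Reactants: 1 3-methylbut-2-enal (prenal); 2 B-allyldiisopinocampheylborane derived from (+)-α-pinene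
Product: 3 (4S)-6-methylhepta-1,5-dien-4-ol
Conditions: Et2O, −78 °C, 2 h; then 3 M NaOH, 30% H2O2, 0 °C → rt
Reagents that add atoms: none
Why: Brown asymmetric allylboration through a closed chair transition state, in which the isopinocampheyl groups from (+)-α-pinene deliver the allyl group to the Si face of the enal and so set the (S)-carbinol that becomes C5'.

**Step 2**
Reactants: 3 (4S)-6-methylhepta-1,5-dien-4-ol
Product: 4 (4S)-4-hydroxy-6-methylhept-5-en-2-one
Conditions: PdCl2 (10 mol %), CuCl (30 mol %), O2 (1 atm), DMF/H2O 7:1, rt
Reagents that add atoms: water, O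
Why: Tsuji–Wacker oxidation, in which divalent palladium binds only the unhindered terminal alkene and water adds at the internal carbon (Markovnikov) to give the methyl ketone, leaving the trisubstituted alkene and the carbinol stereocentre untouched.

**Step 3**
Reactants: 4 (4S)-4-hydroxy-6-methylhept-5-en-2-one; 5 chloroacetyl chloride
Product: 6 (4S)-6-methyl-2-oxohept-5-en-4-yl 2-chloroacetate
Conditions: pyridine (1.5 equiv), CH2Cl2, −20 → 0 °C; crude product used directly
Reagents that add atoms: none
Why: O-acylation of the secondary alcohol (nucleophilic acyl substitution) under cold, weakly basic conditions that do not enolise the ketone, so the C–O stereocentre is retained and β-elimination is held back.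

**Step 4**
Reactants: 6 (4S)-6-methyl-2-oxohept-5-en-4-yl 2-chloroacetate
Product: 9 (1R,4S,6R)-6-methyl-4-(2-methylprop-1-en-1-yl)-3,7-dioxabicyclo[4.1.0]heptan-2-one, via lithium chloroenolate 7 (not isolated), via lithium chlorohydrin alkoxide 8 (not isolated)
Conditions: LiN(SiMe3)2 (1.1 equiv), THF (0.02 M), −78 °C, 1 h; then warm to 0 °C
Reagents that add atoms: none
Why: Proposed new method: an intramolecular Darzens glycidic ester condensation in which the ClCH2 group (the most acidic, least hindered C–H) is deprotonated to the enolate with Cl cis to the alkoxy oxygen, which adds to the tethered methyl ketone through a lithium-bridged chair (alkenyl group equatorial, new C–O bond axial and therefore trans to it), and the alkoxide then displaces the anti-periplanar axial chloride with inversion to close the cis-fused oxirane, so C3' and C2' are both relayed from C5' (a chloro epimer that cannot close would equilibrate by enolisation); the closest known reactions are the intermolecular Darzens condensation of α-chloro esters with ketones and the SmI2-mediated intramolecular Reformatsky cyclisation of β-(haloacetoxy) ketones, which shows the same sense of 1,3-induction.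

**Step 5**
Reactants: 9 (1R,4S,6R)-6-methyl-4-(2-methylprop-1-en-1-yl)-3,7-dioxabicyclo[4.1.0]heptan-2-one
Product: 10 [(2S,3R)-3-[(2S)-2-hydroxy-4-methylpent-3-en-1-yl]-3-methyloxiran-2-yl]methanol
Conditions: LiBH4 (2 equiv), THF, 0 °C; then aq NH4Cl
Reagents that add atoms: none
Why: Hydride reduction of the α-oxygen-activated lactone through the lactol to the primary alcohol (acyl–oxygen cleavage, so C5' keeps its configuration), under conditions that do not open the trisubstituted epoxide.

**Step 6**
Reactants: 11 2-methoxybenzene-1,3-diol (2-methoxyresorcinol); 12 ethyl propiolate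
Product: 14 7-hydroxy-8-methoxy-2H-chromen-2-one, via Z-cinnamate ester 13 (not isolated)
Conditions: ZnCl2 (1.0 equiv), dioxane, 100 °C
Reagents that add atoms: none
Why: Pechmann-type hydroarylation–lactonisation, in which the Lewis-acid-activated propiolate is attacked by C4 of the resorcinol (ortho and para to the two hydroxyls; C4 and C6 are equivalent) and the Z-cinnamate lactonises onto the neighbouring hydroxyl, giving the coumarin with no stereocentre.

**Step 7**
Reactants: 10 [(2S,3R)-3-[(2S)-2-hydroxy-4-methylpent-3-en-1-yl]-3-methyloxiran-2-yl]methanol; 14 7-hydroxy-8-methoxy-2H-chromen-2-one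
Product: 15 7-{[(2S,3R)-3-[(2S)-2-hydroxy-4-methylpent-3-en-1-yl]-3-methyloxiran-2-yl]methoxy}-8-methoxy-2H-chromen-2-one
Conditions: PPh3 (1.2 equiv), DIAD (1.2 equiv), 14 (1.1 equiv), THF, 0 °C → rt
Reagents that add atoms: none
Why: Mitsunobu etherification, in which the acidic 7-hydroxyl protonates the betaine and its phenoxide displaces the oxyphosphonium of the unhindered primary alcohol by SN2 at the CH2 carbon, so the hindered secondary allylic alcohol, the epoxide and all three stereocentres are untouched.

**Compound list**
1 | 3-methylbut-2-enal (prenal) | CC(C)=CC=O | starting material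
2 | allylbis[(1R,2S,3R,5R)-2,6,6-trimethylbicyclo[3.1.1]heptan-3-yl]borane (B-allyldiisopinocampheylborane from (+)-α-pinene) | C=CCB([C@@H]1C[C@@H]2C[C@H]([C@H]1C)C2(C)C)[C@@H]1C[C@@H]2C[C@H]([C@H]1C)C2(C)C | starting material
3 | (4S)-6-methylhepta-1,5-dien-4-ol | C=CC[C@H](O)C=C(C)C | intermediate
4 | (4S)-4-hydroxy-6-methylhept-5-en-2-one | CC(=O)C[C@H](O)C=C(C)C | intermediate
5 | chloroacetyl chloride | ClCC(Cl)=O | starting material
6 | (4S)-6-methyl-2-oxohept-5-en-4-yl 2-chloroacetate | CC(=O)C[C@H](OC(=O)CCl)C=C(C)C | intermediate
7 | lithium 2-chloro-1-{[(4S)-6-methyl-2-oxohept-5-en-4-yl]oxy}ethen-1-olate, Cl cis to the alkoxy oxygen (not isolated) | [Li+].[O-]/C(=C/Cl)O[C@@H](CC(C)=O)C=C(C)C | intermediate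
8 | lithium (3S,4R,6S)-3-chloro-4-methyl-6-(2-methylprop-1-en-1-yl)-2-oxooxan-4-olate (not isolated) | [Li+].O=C1[C@@H](Cl)[C@@]([O-])(C)C[C@H](O1)C=C(C)C | intermediate
9 | (1R,4S,6R)-6-methyl-4-(2-methylprop-1-en-1-yl)-3,7-dioxabicyclo[4.1.0]heptan-2-one (epoxide oxygen trans to the alkenyl group) | O=C1[C@@H]2O[C@]2(C)C[C@H](O1)C=C(C)C | intermediate
10 | [(2S,3R)-3-[(2S)-2-hydroxy-4-methylpent-3-en-1-yl]-3-methyloxiran-2-yl]methanol | OC[C@@H]1O[C@]1(C)C[C@H](O)C=C(C)C | intermediate
11 | 2-methoxybenzene-1,3-diol | COc1c(O)cccc1O | starting material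
12 | ethyl propiolate | C#CC(=O)OCC | starting material
13 | ethyl (2Z)-3-(2,4-dihydroxy-3-methoxyphenyl)prop-2-enoate (not isolated) | CCOC(=O)/C=C\c1ccc(O)c(OC)c1O | intermediate
14 | 7-hydroxy-8-methoxy-2H-chromen-2-one | COc1c(O)ccc2ccc(=O)oc12 | intermediate
15 | 7-{[(2S,3R)-3-[(2S)-2-hydroxy-4-methylpent-3-en-1-yl]-3-methyloxiran-2-yl]methoxy}-8-methoxy-2H-chromen-2-one | COc1c(OC[C@@H]2O[C@]2(C)C[C@H](O)C=C(C)C)ccc2ccc(=O)oc12 | target

**Total step count:** 7.
**Longest linear sequence:** 6 (steps 1, 2, 3, 4, 5, 7); step 6 is a one-step side branch.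

**Three steps most likely to fail**

Step 4 is the main risk. The β-acyloxy ketone can lose chloroacetate by E1cB elimination to the conjugated dienone, the methyl ketone enolate can attack the ester, and the 1,3-induction is predicted, not proven. The fallback sets out from hydroxy ketone 4 and comes back at epoxy lactone 9. Compound 4 is heated with ketenylidenetriphenylphosphorane (Ph3P=C=C=O) in toluene. The alcohol adds to the cumulated ylide to give the ester ylide (4S)-6-methyl-2-oxohept-5-en-4-yl (triphenylphosphoranylidene)acetate F1. F1 closes by intramolecular Wittig olefination onto the methyl ketone to the unsaturated lactone (6S)-4-methyl-6-(2-methylprop-1-en-1-yl)-5,6-dihydro-2H-pyran-2-one F2. Weitz–Scheffer epoxidation of F2 (tBuOOH, catalytic benzyltrimethylammonium hydroxide, THF, 0 °C) adds the peroxide anti to the pseudo-equatorial alkenyl group and gives 9. This replaces the one-pot double closure with two conventional ring-forming steps.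

Step 7 is the second risk. The secondary allylic alcohol may also be activated, and the C5' hydroxyl can attack the activated C1' intramolecularly to form a six-membered cyclic ether. The fallback sets out from epoxy diol 10 and comes back at target 15. The primary hydroxyl is sulfonylated selectively (TsCl, pyridine, CH2Cl2, 0 °C) to [(2S,3R)-3-[(2S)-2-hydroxy-4-methylpent-3-en-1-yl]-3-methyloxiran-2-yl]methyl 4-methylbenzenesulfonate F3. F3 is then displaced at C1' by the phenoxide of 14 (Cs2CO3, DMF, rt), the usual regiochemistry for 2,3-epoxy sulfonates. This replaces the redox condensation with stepwise activation and SN2 displacement.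

Step 3 is the third risk. The product is a β-(chloroacetoxy) ketone that is also an allylic ester, so elimination or ionisation can occur during acylation or purification. The fallback sets out from dienol 3 and comes back at keto ester 6, bypassing 4. Compound 3 is acylated first (chloroacetyl chloride, pyridine, CH2Cl2, 0 °C) to (4S)-6-methylhepta-1,5-dien-4-yl 2-chloroacetate F4, which has no ketone and cannot eliminate. The Tsuji–Wacker oxidation (PdCl2, CuCl, O2, DMF/H2O) is then run on F4 and gives 6 under non-basic conditions.

**Further compounds**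
F1 | step 4 | (4S)-6-methyl-2-oxohept-5-en-4-yl (triphenylphosphoranylidene)acetate | CC(=O)C[C@H](OC(=O)C=P(c1ccccc1)(c1ccccc1)c1ccccc1)C=C(C)C
F2 | step 4 | (6S)-4-methyl-6-(2-methylprop-1-en-1-yl)-5,6-dihydro-2H-pyran-2-one | O=C1C=C(C)C[C@H](O1)C=C(C)C
F3 | step 7 | [(2S,3R)-3-[(2S)-2-hydroxy-4-methylpent-3-en-1-yl]-3-methyloxiran-2-yl]methyl 4-methylbenzenesulfonate | Cc1ccc(cc1)S(=O)(=O)OC[C@@H]1O[C@]1(C)C[C@H](O)C=C(C)C
F4 | step 3 | (4S)-6-methylhepta-1,5-dien-4-yl 2-chloroacetate | C=CC[C@H](OC(=O)CCl)C=C(C)C
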